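**Retrosynthetic overview**
1. Target 21 ⇐ diester 20 by double saponification.
2. 20 ⇐ C8–C9 bond: alkenyl iodide 14 + δ-boryl (Z)-enoate 19, a vinylogous homoenolate made in the flask from (Z)-dienoate 18 and 9-BBN (B-alkyl Suzuki); 18 ⇐ acrolein + phosphonate 16.
3. 14 ⇐ Z-selective Ando olefination of 3-(furan-3-yl)propanal 13 with phosphonate 10; 10 ⇐ diiodide 8 + phosphonoacetate 9.
4. 8 ⇐ alkynal 4 (Schwartz reduction/hydrozirconation–iodination, then Appel) ⇐ (R)-carvone 1 by epoxidation and Eschenmoser–Tanabe ring fragmentation; the single stereocentre comes from carvone.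
5. Rings: none is formed; the furan is bought as 3-bromofuran and the carvone ring is opened in step 2.

Assumption: the target is taken exactly as the SMILES, i.e. (2Z,5R,7E,11Z) in tridecadienedioic acid numbering; ethyl 2-[bis(2-methylphenoxy)phosphoryl]acetate (Ando reagent) and Cp2Zr(H)Cl are bought.

**Route**

Step 1
Reactants: 1 (R)-(−)-carvone
Product: 2 (1R,4R,6R)-1-methyl-4-(prop-1-en-2-yl)-7-oxabicyclo[4.1.0]heptan-2-one
Conditions: 30% aq H2O2, NaOH (cat.), MeOH, 0 °C
Reagents that add atoms: hydrogen peroxide, OO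
Why: Weitz–Scheffer nucleophilic epoxidation attacks only the electron-poor enone C=C (the isopropenyl group is inert) anti to the isopropenyl group, and the carvone stereocentre that becomes C5 of the target is carried through unchanged.

Step 2
Reactants: 2 (1R,4R,6R)-1-methyl-4-(prop-1-en-2-yl)-7-oxabicyclo[4.1.0]heptan-2-one
Product: 4 (3S)-3-(prop-1-en-2-yl)hept-5-ynal, via epoxy ketone tosylhydrazone 3 (not isolated)
Conditions: TsNHNH2 (1.0 equiv), AcOH/CH2Cl2 1:1, −20 °C → rt
Reagents that add atoms: none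
Why: Eschenmoser–Tanabe fragmentation: the tosylhydrazone opens the epoxide and then loses N2 and sulfinate with cleavage of the former Cα–Cβ ring bond, giving a methyl alkyne on one arm and an aldehyde on the other without touching the stereocentre (the descriptor becomes S only through CIP priorities).

Step 3
Reactants: 4 (3S)-3-(prop-1-en-2-yl)hept-5-ynal
Product: 7 (3S,5E)-6-iodo-3-(prop-1-en-2-yl)hept-5-en-1-ol, via alkynyl zirconium alkoxide 5 (not isolated), via alkenylzirconocene alkoxide 6 (not isolated)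
Conditions: Cp2Zr(H)Cl (2.5 equiv), THF, 0 °C → rt, 2 h; then I2, −78 → 0 °C; aq Na2S2O3/NaHCO3
Reagents that add atoms: iodine, II
Why: Schwartz hydrozirconation–iodinolysis: the first equivalent of Cp2Zr(H)Cl reduces the aldehyde to the zirconium alkoxide, the second adds Zr–H syn across the alkyne and the slight excess equilibrates zirconium to the less hindered methyl-bearing carbon, and iodinolysis with retention gives the (E)-2-iodoalkene while the hindered 1,1-disubstituted alkene reacts much more slowly.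

Step 4
Reactants: 7 (3S,5E)-6-iodo-3-(prop-1-en-2-yl)hept-5-en-1-ol
Product: 8 (2E,5S)-2,7-diiodo-5-(prop-1-en-2-yl)hept-2-ene
Conditions: I2, PPh3, imidazole, CH2Cl2, 0 °C → rt
Reagents that add atoms: iodine, II
Why: Appel-type (Garegg–Samuelsson) iodination replaces the primary hydroxyl by SN2 displacement of the oxyphosphonium while the alkenes and the alkenyl iodide are inert.

Step 5
Reactants: 8 (2E,5S)-2,7-diiodo-5-(prop-1-en-2-yl)hept-2-ene; 9 ethyl 2-[bis(2-methylphenoxy)phosphoryl]acetate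
Product: 10 ethyl (2RS,5R,7E)-2-[bis(2-methylphenoxy)phosphoryl]-8-iodo-5-(prop-1-en-2-yl)non-7-enoate
Conditions: 9 (2.0 equiv), NaH (1.8 equiv), DMSO, rt; then 8, 50 °C
Reagents that add atoms: none
Why: SN2 C-alkylation of the stabilised phosphonoacetate anion by the primary alkyl iodide; the sp2 C–I bond does not react and the new C2 centre (epimer mixture) is destroyed in step 7.

Step 6
Reactants: 11 3-bromofuran; 12 prop-2-en-1-ol (allyl alcohol)
Product: 13 3-(furan-3-yl)propanal
Conditions: Pd(OAc)2 (3 mol %), Bu4NCl, NaHCO3, DMF, 70 °C, sealed tube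
Reagents that add atoms: none
Why: Heck arylation of allyl alcohol under Jeffery conditions: the furyl–Pd adds to the terminal carbon and β-hydride elimination towards the carbinol followed by tautomerisation gives the 3-arylpropanal.

Step 7
Reactants: 10 ethyl (2RS,5R,7E)-2-[bis(2-methylphenoxy)phosphoryl]-8-iodo-5-(prop-1-en-2-yl)non-7-enoate; 13 3-(furan-3-yl)propanal
Product: 14 ethyl (2Z,5R,7E)-2-[3-(furan-3-yl)propylidene]-8-iodo-5-(prop-1-en-2-yl)non-7-enoate
Conditions: NaH, THF, −78 °C; then 13, −78 → 0 °C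
Reagents that add atoms: none
Why: Ando Z-selective Horner–Wadsworth–Emmons olefination: the diaryl phosphonate makes oxaphosphetane collapse fast and kinetically controlled, which places the furylethyl group cis to the ester (2Z, typically ≥ 9:1).

Step 8
Reactants: 9 ethyl 2-[bis(2-methylphenoxy)phosphoryl]acetate; 15 5-bromo-2-methylpent-2-ene
Product: 16 ethyl (2RS)-2-[bis(2-methylphenoxy)phosphoryl]-6-methylhept-5-enoate
Conditions: NaH, DMSO, rt; then 15, NaI (cat.), 50 °C
Reagents that add atoms: none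
Why: SN2 C-alkylation of the phosphonoacetate anion by the primary homoallylic bromide.

Step 9
Reactants: 16 ethyl (2RS)-2-[bis(2-methylphenoxy)phosphoryl]-6-methylhept-5-enoate; 17 acrolein
Product: 18 ethyl (2Z)-2-(4-methylpent-3-en-1-yl)penta-2,4-dienoate
Conditions: NaH, THF, −78 °C; then freshly distilled acrolein, −78 → −20 °C
Reagents that add atoms: none
Why: Ando Z-selective Horner–Wadsworth–Emmons olefination by 1,2-addition to acrolein at low temperature gives the (2Z)-dienoate with the vinyl group cis to the ester.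

Step 10
Reactants: 14 ethyl (2Z,5R,7E)-2-[3-(furan-3-yl)propylidene]-8-iodo-5-(prop-1-en-2-yl)non-7-enoate; 18 ethyl (2Z)-2-(4-methylpent-3-en-1-yl)penta-2,4-dienoate
Product: 20 diethyl (2Z,5R,7E,11Z)-2-[3-(furan-3-yl)propylidene]-8-methyl-12-(4-methylpent-3-en-1-yl)-5-(prop-1-en-2-yl)trideca-7,11-dienedioate, via delta-boryl enoate 19 (not isolated)
Conditions: 18 (1.5 equiv), 9-BBN (1.4 equiv), THF, 0 °C → rt; then 14, Pd(dppf)Cl2 (5 mol %), AsPh3, Cs2CO3, DMF/H2O, rt
Reagents that add atoms: none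
Why: Proposed new method: a 2,4-dienoate has not, as far as I know, been used in this way as a δ-boryl (vinylogous homoenolate) donor; 9-BBN should add anti-Markovnikov to the only monosubstituted C=C of 18 (the trisubstituted and ester-conjugated alkenes and the ester react far more slowly), which puts nucleophilic boron on C5, a carbon that is electrophilic in the parent dienoate, and this primary borane then undergoes B-alkyl Suzuki–Miyaura coupling with the electrophilic alkenyl iodide carbon with retention at sp2 carbon, leaving both Z-enoates and the stereocentre untouched; the closest known chemistry is 9-BBN hydroboration of terminal 1,3-dienes to homoallylic boranes and their Pd(dppf)/AsPh3/Cs2CO3 coupling with 2-iodoalk-2-enes.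

Step 11
Reactants: 20 diethyl (2Z,5R,7E,11Z)-2-[3-(furan-3-yl)propylidene]-8-methyl-12-(4-methylpent-3-en-1-yl)-5-(prop-1-en-2-yl)trideca-7,11-dienedioate
Product: 21 (2Z,5R,7E,11Z)-2-[3-(furan-3-yl)propylidene]-8-methyl-12-(4-methylpent-3-en-1-yl)-5-(prop-1-en-2-yl)trideca-7,11-dienedioic acid (CNP0235727.1)
Conditions: LiOH·H2O (excess), THF/MeOH/H2O, 45 °C; then 1 M HCl to pH 3, 0 °C
Reagents that add atoms: lithium hydroxide, [Li+].[OH-]
Why: Saponification (BAc2 ester hydrolysis) of both ethyl esters; the trisubstituted enoates do not isomerise under these conditions and brief cold acidification spares the furan.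

**Compound list**
1 | (R)-(−)-carvone | CC1=CC[C@H](CC1=O)C(C)=C | starting material
2 | (1R,4R,6R)-1-methyl-4-(prop-1-en-2-yl)-7-oxabicyclo[4.1.0]heptan-2-one | C[C@@]12O[C@@H]1C[C@@H](C(C)=C)CC2=O | intermediate
3 | N-tosylhydrazone of 2 | C[C@@]12O[C@@H]1C[C@@H](C(C)=C)CC2=NNS(=O)(=O)c3ccc(C)cc3 | intermediate
4 | (3S)-3-(prop-1-en-2-yl)hept-5-ynal (S by CIP priority change only) | C=C(C)[C@@H](CC#CC)CC=O | intermediate
5 | chlorobis(cyclopentadienyl)zirconium (3S)-3-(prop-1-en-2-yl)hept-5-yn-1-olate | C=C(C)[C@@H](CC#CC)CCO[Zr](Cl)(C1C=CC=C1)C1C=CC=C1 | intermediate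
6 | (E)-alkenylzirconocene chloride of 5, Zr on the methyl-bearing carbon | C=C(C)[C@@H](C/C=C(\C)[Zr](Cl)(C1C=CC=C1)C1C=CC=C1)CCO[Zr](Cl)(C1C=CC=C1)C1C=CC=C1 | intermediate
7 | (3S,5E)-6-iodo-3-(prop-1-en-2-yl)hept-5-en-1-ol | C=C(C)[C@@H](C/C=C(\C)I)CCO | intermediate
8 | (2E,5S)-2,7-diiodo-5-(prop-1-en-2-yl)hept-2-ene | C=C(C)[C@@H](C/C=C(\C)I)CCI | intermediate
9 | ethyl 2-[bis(2-methylphenoxy)phosphoryl]acetate | CCOC(=O)CP(=O)(Oc1ccccc1C)Oc1ccccc1C | starting material
10 | ethyl (2RS,5R,7E)-2-[bis(2-methylphenoxy)phosphoryl]-8-iodo-5-(prop-1-en-2-yl)non-7-enoate | C=C(C)[C@@H](C/C=C(\C)I)CCC(C(=O)OCC)P(=O)(Oc1ccccc1C)Oc1ccccc1C | intermediate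
11 | 3-bromofuran | Brc1ccoc1 | starting material
12 | prop-2-en-1-ol | C=CCO | starting material
13 | 3-(furan-3-yl)propanal | O=CCCc1ccoc1 | intermediate
14 | ethyl (2Z,5R,7E)-2-[3-(furan-3-yl)propylidene]-8-iodo-5-(prop-1-en-2-yl)non-7-enoate | C=C(C)[C@@H](C/C=C(\C)I)CC/C(=C/CCc1ccoc1)C(=O)OCC | intermediate
15 | 5-bromo-2-methylpent-2-ene | CC(C)=CCCBr | starting material
16 | ethyl (2RS)-2-[bis(2-methylphenoxy)phosphoryl]-6-methylhept-5-enoate | CCOC(=O)C(CCC=C(C)C)P(=O)(Oc1ccccc1C)Oc1ccccc1C | intermediate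
17 | acrolein | C=CC=O | starting material
18 | ethyl (2Z)-2-(4-methylpent-3-en-1-yl)penta-2,4-dienoate | C=C/C=C(/CCC=C(C)C)C(=O)OCC | intermediate
19 | ethyl (2Z)-5-(9-borabicyclo[3.3.1]nonan-9-yl)-2-(4-methylpent-3-en-1-yl)pent-2-enoate | CCOC(=O)/C(CCC=C(C)C)=C\CCB1C2CCCC1CCC2 | intermediate
20 | diethyl (2Z,5R,7E,11Z)-2-[3-(furan-3-yl)propylidene]-8-methyl-12-(4-methylpent-3-en-1-yl)-5-(prop-1-en-2-yl)trideca-7,11-dienedioate | C=C(C)[C@@H](C/C=C(\C)CC/C=C(/CCC=C(C)C)C(=O)OCC)CC/C(=C/CCc1ccoc1)C(=O)OCC | intermediate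
21 | (2Z,5R,7E,11Z)-2-[3-(furan-3-yl)propylidene]-8-methyl-12-(4-methylpent-3-en-1-yl)-5-(prop-1-en-2-yl)trideca-7,11-dienedioic acid | C=C(C)[C@@H](C/C=C(\C)CC/C=C(/CCC=C(C)C)C(=O)O)CC/C(=C/CCc1ccoc1)C(=O)O | target

**Totals and risks**
Total step count: 11. Longest linear sequence: 8 steps (1 → 2 → 4 → 7 → 8 → 10 → 14 → 20 → 21).

Step 10 is the most likely to fail. The danger is that 9-BBN adds to C4 instead of C5 of the electron-poor dienoate, attacks the ester, or that the borane protodeboronates. The fallback sets out from 14 and comes back at 20. Negishi coupling of 14 with the commercial aldehyde homoenolate reagent [2-(1,3-dioxolan-2-yl)ethyl]zinc bromide (Pd(PPh3)4, THF, 50 °C) gives ethyl (2Z,5R,7E)-10-(1,3-dioxolan-2-yl)-2-[3-(furan-3-yl)propylidene]-8-methyl-5-(prop-1-en-2-yl)dec-7-enoate F4. Mild acetal hydrolysis (PPTS, acetone/H2O, reflux) gives ethyl (2Z,5R,7E)-2-[3-(furan-3-yl)propylidene]-8-methyl-11-oxo-5-(prop-1-en-2-yl)undec-7-enoate F5. Ando olefination of this aldehyde with phosphonate 16 (NaH, THF, −78 → 0 °C) gives 20.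

Step 3 is next. Zirconium may end on the wrong alkyne carbon, or the excess hydride may attack the isopropenyl group. The fallback sets out from 4 and comes back at 7. NaBH4 (MeOH, 0 °C) gives (3S)-3-(prop-1-en-2-yl)hept-5-yn-1-ol F1. Copper-catalysed borylcupration–protonation ((SIPr)CuCl, NaOtBu, B2pin2, MeOH, THF, rt) does not touch unactivated alkenes and should deliver boron syn to the less hindered methyl-bearing carbon, giving (3S,5Z)-3-(prop-1-en-2-yl)-6-(4,4,5,5-tetramethyl-1,3,2-dioxaborolan-2-yl)hept-5-en-1-ol F2. Its regioselectivity is ligand-controlled and would need to be checked. Iododeboronation with retention (NaOH, then I2, THF/H2O, 0 °C) gives 7.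

Step 6 is third. The Heck reaction of the volatile, electron-rich 3-bromofuran may give low conversion or the branched aldehyde. The fallback sets out from 11 and comes back at 13. Bromine–lithium exchange (n-BuLi, THF, −78 °C) and opening of oxetane (BF3·OEt2, −78 °C) gives 3-(furan-3-yl)propan-1-ol F3, and Dess–Martin oxidation (CH2Cl2, NaHCO3, rt) gives 13.

**Further compounds**
F1 | step 3 | (3S)-3-(prop-1-en-2-yl)hept-5-yn-1-ol | C=C(C)[C@@H](CC#CC)CCO
F2 | step 3 | (3S,5Z)-3-(prop-1-en-2-yl)-6-(4,4,5,5-tetramethyl-1,3,2-dioxaborolan-2-yl)hept-5-en-1-ol | C=C(C)[C@@H](C/C=C(\C)B1OC(C)(C)C(C)(C)O1)CCO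
F3 | step 6 | 3-(furan-3-yl)propan-1-ol | OCCCc1ccoc1
F4 | step 10 | ethyl (2Z,5R,7E)-10-(1,3-dioxolan-2-yl)-2-[3-(furan-3-yl)propylidene]-8-methyl-5-(prop-1-en-2-yl)dec-7-enoate | C=C(C)[C@@H](C/C=C(\C)CCC1OCCO1)CC/C(=C/CCc1ccoc1)C(=O)OCC
F5 | step 10 | ethyl (2Z,5R,7E)-2-[3-(furan-3-yl)propylidene]-8-methyl-11-oxo-5-(prop-1-en-2-yl)undec-7-enoate | C=C(C)[C@@H](C/C=C(\C)CCC=O)CC/C(=C/CCc1ccoc1)C(=O)OCC
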